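**Plan**
- Retrosynthesis first restores the benzylic carbonyl and the O-benzyl group (macrocyclic ketone 22). Ring B is then cut at C2–C3 and C4–C5, which opens the para-phenylene and the 20-membered ring together and leads to the open-chain diene-ynone 20.
- The enabling feature is ring B itself: a para-phenylene with the ring A oxygen on C1 and the bridge carbon on C4. C2/C1/C6/C5 map onto a 2-oxygenated butadiene carried by the ring A oxygen, and C3/C4 onto a terminal ynone on the ring C arm.
- Further cuts: the O–C(=CH2) unit of the diene (aryl acrylate, ester methylenation), the ring D–CH2 bond of the A–D bibenzyl (hydroboration/B-alkyl Suzuki), the ring C–O bond of the C–O–D ether (SNAr), and the two C–C bonds of the ynone arm (Wittig homologation, acetylide addition).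
- Forward: rings C and D are joined by SNAr, the alkynol arm is grown on ring C, ring A is attached by B-alkyl Suzuki coupling, the diene is raised on the ring A oxygen, the ynone is unmasked, ring B and the macrocycle form in one operation, and hydrogenolysis gives pakyonol.
- Stereochemistry: the target has no stereogenic element; the only stereocentre on the way (the carbinol of 11–19) is racemic and is erased by oxidation.

Key step: step 14

Assumption: pakyonol as drawn has no stereocentre and its 20-membered ring is taken to be conformationally mobile (no isolable atropisomers), so the compound is achiral and no asymmetric step is required.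

**Route**

Step 1
Reactants: 1 isovanillin
Product: 2 3-(tert-butyldimethylsilyloxy)-4-methoxybenzaldehyde
Conditions: TBSCl, imidazole, DMF, rt
Reagents that add atoms: tert-butyldimethylsilyl chloride, CC(C)(C)[Si](C)(C)Cl
Why: Silylation of a phenol under Corey conditions is routine, leaves the aldehyde untouched and masks the O–H that would otherwise consume 9-BBN in step 9.

Step 2
Reactants: 2 3-(tert-butyldimethylsilyloxy)-4-methoxybenzaldehyde
Product: 3 tert-butyl(2-methoxy-5-vinylphenoxy)dimethylsilane
Conditions: Ph3PCH3Br, KHMDS, THF, 0 °C→rt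
Reagents that add atoms: methyltriphenylphosphonium bromide, C[P+](c1ccccc1)(c1ccccc1)c1ccccc1.[Br-]
Why: Wittig methylenation of an aromatic aldehyde with the non-stabilised ylide is reliable, and the aryl silyl ether tolerates the preformed, alkoxide-free ylide.

Step 3
Reactants: 4 4-fluoro-3-hydroxybenzaldehyde
Product: 5 3-(benzyloxy)-4-fluorobenzaldehyde
Conditions: BnBr, K2CO3, DMF, rt
Reagents that add atoms: benzyl bromide, BrCc1ccccc1
Why: Williamson O-benzylation of the phenoxide is fast at room temperature, where the aryl fluoride is not yet displaced.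

Step 4
Reactants: 5 3-(benzyloxy)-4-fluorobenzaldehyde; 6 3-bromophenol
Product: 7 3-(benzyloxy)-4-(3-bromophenoxy)benzaldehyde
Conditions: K2CO3, DMF, 130 °C
Reagents that add atoms: none
Why: Nucleophilic aromatic substitution by the phenoxide displaces the fluoride para to the formyl group, while the unactivated aryl bromide is inert.

Step 5
Reactants: 7 3-(benzyloxy)-4-(3-bromophenoxy)benzaldehyde
Product: 8 2-(benzyloxy)-1-(3-bromophenoxy)-4-(2-methoxyvinyl)benzene (E/Z mixture)
Conditions: MeOCH2PPh3Cl, KHMDS, THF, 0 °C→rt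
Reagents that add atoms: (methoxymethyl)triphenylphosphonium chloride, COC[P+](c1ccccc1)(c1ccccc1)c1ccccc1.[Cl-]
Why: The Wittig reaction with methoxymethylenetriphenylphosphorane is the standard one-carbon homologation of an aryl aldehyde, and the alkene geometry is irrelevant because both isomers hydrolyse to the same aldehyde.

Step 6
Reactants: 8 2-(benzyloxy)-1-(3-bromophenoxy)-4-(2-methoxyvinyl)benzene
Product: 9 2-[3-(benzyloxy)-4-(3-bromophenoxy)phenyl]acetaldehyde
Conditions: 2 M aq HCl, THF, 50 °C; crude used directly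
Reagents that add atoms: water, O
Why: Acid hydrolysis of the enol ether proceeds by C-protonation and hemiacetal collapse, conditions that benzyl and diaryl ethers withstand.

Step 7
Reactants: 9 2-[3-(benzyloxy)-4-(3-bromophenoxy)phenyl]acetaldehyde; 10 ethynyltriisopropylsilane
Product: 11 rac-1-[3-(benzyloxy)-4-(3-bromophenoxy)phenyl]-4-(triisopropylsilyl)but-3-yn-2-ol
Conditions: 10, n-BuLi, THF, −78 °C; then 9, −78→−30 °C; aq NH4Cl
Reagents that add atoms: none
Why: 1,2-Addition of the preformed lithium acetylide to the aldehyde at low temperature should outrun enolisation and leaves the aryl bromide untouched; the new carbinol centre is formed racemic, which is acceptable because step 13 removes it.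

Step 8
Reactants: 11 rac-1-[3-(benzyloxy)-4-(3-bromophenoxy)phenyl]-4-(triisopropylsilyl)but-3-yn-2-ol
Product: 12 rac-{[1-(3-(benzyloxy)-4-(3-bromophenoxy)phenyl)-4-(triisopropylsilyl)but-3-yn-2-yl]oxy}(tert-butyl)dimethylsilane
Conditions: TBSCl, imidazole, DMF, rt
Reagents that add atoms: tert-butyldimethylsilyl chloride, CC(C)(C)[Si](C)(C)Cl
Why: Silylation of the secondary propargylic alcohol removes the acidic O–H ahead of the borane and titanium reagents and adds steric shielding next to the alkyne.

Step 9
Reactants: 3 tert-butyl(2-methoxy-5-vinylphenoxy)dimethylsilane; 12 rac-{[1-(3-(benzyloxy)-4-(3-bromophenoxy)phenyl)-4-(triisopropylsilyl)but-3-yn-2-yl]oxy}(tert-butyl)dimethylsilane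
Product: 15 rac-5-[2-(3-{2-(benzyloxy)-4-[2-(tert-butyldimethylsilyloxy)-4-(triisopropylsilyl)but-3-yn-1-yl]phenoxy}phenyl)ethyl]-2-methoxyphenol, via alkylborane 13 (not isolated), via bis-silyl ether 14 (not isolated)
Conditions: 3 (1.5 equiv), 9-BBN (1.4 equiv B–H), THF, 0 °C→rt; then 12, Pd(dppf)Cl2 (5 mol %), aq K3PO4, DMF, 60 °C; then K2CO3, MeOH, rt
Reagents that add atoms: none
Why: Anti-Markovnikov hydroboration of the styrene with 9-BBN followed by B-alkyl Suzuki–Miyaura coupling with the aryl bromide forges the ArCH2CH2–Ar link, and carbonate in methanol then cleaves only the phenolic silyl ether, which is far more base-labile than the secondary alkyl TBS ether or the TIPS-alkyne.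

Step 10
Reactants: 15 rac-5-[2-(3-{2-(benzyloxy)-4-[2-(tert-butyldimethylsilyloxy)-4-(triisopropylsilyl)but-3-yn-1-yl]phenoxy}phenyl)ethyl]-2-methoxyphenol; 16 acryloyl chloride
Product: 17 rac-5-[2-(3-{2-(benzyloxy)-4-[2-(tert-butyldimethylsilyloxy)-4-(triisopropylsilyl)but-3-yn-1-yl]phenoxy}phenyl)ethyl]-2-methoxyphenyl acrylate
Conditions: Et3N, CH2Cl2, BHT (cat.), −20→0 °C
Reagents that add atoms: none
Why: O-Acylation of the only free hydroxyl group with an acid chloride and a tertiary amine is routine, and low temperature with an inhibitor suppresses acrylate polymerisation.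

Step 11
Reactants: 17 rac-5-[2-(3-{2-(benzyloxy)-4-[2-(tert-butyldimethylsilyloxy)-4-(triisopropylsilyl)but-3-yn-1-yl]phenoxy}phenyl)ethyl]-2-methoxyphenyl acrylate
Product: 18 rac-{[1-(3-(benzyloxy)-4-{3-[2-(3-(buta-1,3-dien-2-yloxy)-4-methoxyphenyl)ethyl]phenoxy}phenyl)-4-(triisopropylsilyl)but-3-yn-2-yl]oxy}(tert-butyl)dimethylsilane
Conditions: Tebbe reagent (1.3 equiv), pyridine (cat.), THF–toluene, −40→0 °C; aq NaOH quench, basic alumina
Reagents that add atoms: Tebbe reagent, C[Al-]1(C)C[Ti]([Cl+]1)(C1C=CC=C1)C1C=CC=C1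
Why: Tebbe methylenation turns an ester C=O into an enol ether, aryl esters and α,β-unsaturated esters being established substrates; the ester is the only carbonyl group present, and the TIPS-capped, α-branched alkyne should be too hindered for [2+2] capture of the titanium methylidene.

Step 12
Reactants: 18 rac-{[1-(3-(benzyloxy)-4-{3-[2-(3-(buta-1,3-dien-2-yloxy)-4-methoxyphenyl)ethyl]phenoxy}phenyl)-4-(triisopropylsilyl)but-3-yn-2-yl]oxy}(tert-butyl)dimethylsilane
Product: 19 rac-1-(3-(benzyloxy)-4-{3-[2-(3-(buta-1,3-dien-2-yloxy)-4-methoxyphenyl)ethyl]phenoxy}phenyl)but-3-yn-2-ol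
Conditions: TBAF (3 equiv), THF, 0 °C→rt
Reagents that add atoms: none
Why: Fluoride cleaves both the O–Si and the C(sp)–Si bond, and the basic, non-acidic medium leaves the acid-labile aryloxydiene intact.

Step 13
Reactants: 19 rac-1-(3-(benzyloxy)-4-{3-[2-(3-(buta-1,3-dien-2-yloxy)-4-methoxyphenyl)ethyl]phenoxy}phenyl)but-3-yn-2-ol
Product: 20 1-(3-(benzyloxy)-4-{3-[2-(3-(buta-1,3-dien-2-yloxy)-4-methoxyphenyl)ethyl]phenoxy}phenyl)but-3-yn-2-one
Conditions: Dess–Martin periodinane, NaHCO3, CH2Cl2, 0 °C; filtered through neutral alumina and used at once in dilute solution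
Reagents that add atoms: none
Why: Bicarbonate-buffered Dess–Martin oxidation of a secondary propargylic alcohol gives the terminal ynone under near-neutral conditions that spare the enol ether diene, and it removes the only stereocentre of the route.

Step 14
Reactants: 20 1-(3-(benzyloxy)-4-{3-[2-(3-(buta-1,3-dien-2-yloxy)-4-methoxyphenyl)ethyl]phenoxy}phenyl)but-3-yn-2-one
Product: 22 O-benzyl macrocyclic ketone (20-membered deoxybenzoin with the carbonyl on ring B), via cyclohexa-1,4-diene cycloadduct 21 (not isolated)
Conditions: PhCl (0.5 mM, slow addition of 20), BHT (cat.), 130 °C; then DDQ (1.2 equiv), rt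
Reagents that add atoms: none
Why: Proposed new method: a thermal normal-electron-demand [4+2] cycloaddition between the 2-aryloxybuta-1,3-diene (HOMO raised by the oxygen, largest coefficient on the CH2 terminus next to the oxygen-bearing carbon) and the terminal ynone (largest LUMO coefficient on the β-CH) joins that diene terminus to the alkyne CH and the other terminus to the acyl-bearing carbon, giving the skipped cyclohexa-1,4-diene 21, which DDQ dehydrogenates to the benzene ring by hydride abstraction from a doubly allylic CH2 followed by proton loss. The closest known reactions are intermolecular Diels–Alder additions of 2-alkoxy- or 2-silyloxybutadienes to alkynyl ketones followed by oxidation to para-substituted aryl ketones, and macrocyclising intramolecular Diels–Alder/aromatisation sequences that build the arene of a cyclophane; a 20-membered closure with this diene/dienophile pair has no direct precedent. Ring B closes through the concerted six-membered [4+2] transition state, and the 20-membered ring closes in the same event because the two new bonds (C2–C3 and C4–C5 of ring B) tie together the two ends of the open chain, the whole tether lying outside the new six-membered ring. No stereocentre results, since the sp3 carbons of 21 become aromatic CH. The step needs para rather than meta regiochemistry, which the matched aryloxy-donor/acyl-acceptor polarisation secures and the long flexible tether does not oppose; it also needs cyclisation rather than oligomerisation, which sub-millimolar concentration by slow addition and a radical inhibitor are meant to secure.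

Step 15
Reactants: 22 O-benzyl macrocyclic ketone
Product: 23 pakyonol
Conditions: H2 (3 atm), 10% Pd/C, EtOAc–AcOH, HClO4 (cat.), rt
Reagents that add atoms: none
Why: Acid-assisted hydrogenolysis over palladium reduces the electron-rich aryl ketone through the benzylic alcohol to the methylene group and cleaves the benzyl ether in the same operation, while diaryl ethers and the methyl ether are inert.

**Compound list**
1 | isovanillin (3-hydroxy-4-methoxybenzaldehyde) | COc1ccc(C=O)cc1O | starting material
2 | 3-(tert-butyldimethylsilyloxy)-4-methoxybenzaldehyde | COc1ccc(C=O)cc1O[Si](C)(C)C(C)(C)C | intermediate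
3 | tert-butyl(2-methoxy-5-vinylphenoxy)dimethylsilane | COc1ccc(C=C)cc1O[Si](C)(C)C(C)(C)C | intermediate
4 | 4-fluoro-3-hydroxybenzaldehyde | O=Cc1ccc(F)c(O)c1 | starting material
5 | 3-(benzyloxy)-4-fluorobenzaldehyde | O=Cc1ccc(F)c(OCc2ccccc2)c1 | intermediate
6 | 3-bromophenol | Oc1cccc(Br)c1 | starting material
7 | 3-(benzyloxy)-4-(3-bromophenoxy)benzaldehyde | O=Cc1ccc(Oc2cccc(Br)c2)c(OCc2ccccc2)c1 | intermediate
8 | 2-(benzyloxy)-1-(3-bromophenoxy)-4-(2-methoxyvinyl)benzene (E/Z mixture) | COC=Cc1ccc(Oc2cccc(Br)c2)c(OCc2ccccc2)c1 | intermediate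
9 | 2-[3-(benzyloxy)-4-(3-bromophenoxy)phenyl]acetaldehyde | O=CCc1ccc(Oc2cccc(Br)c2)c(OCc2ccccc2)c1 | intermediate
10 | ethynyltriisopropylsilane | C#C[Si](C(C)C)(C(C)C)C(C)C | starting material
11 | rac-1-[3-(benzyloxy)-4-(3-bromophenoxy)phenyl]-4-(triisopropylsilyl)but-3-yn-2-ol | OC(Cc1ccc(Oc2cccc(Br)c2)c(OCc2ccccc2)c1)C#C[Si](C(C)C)(C(C)C)C(C)C | intermediate
12 | rac-{[1-(3-(benzyloxy)-4-(3-bromophenoxy)phenyl)-4-(triisopropylsilyl)but-3-yn-2-yl]oxy}(tert-butyl)dimethylsilane | CC(C)(C)[Si](C)(C)OC(Cc1ccc(Oc2cccc(Br)c2)c(OCc2ccccc2)c1)C#C[Si](C(C)C)(C(C)C)C(C)C | intermediate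
13 | 9-{2-[3-(tert-butyldimethylsilyloxy)-4-methoxyphenyl]ethyl}-9-borabicyclo[3.3.1]nonane (not isolated) | COc1ccc(CCB2C3CCCC2CCC3)cc1O[Si](C)(C)C(C)(C)C | intermediate
14 | rac-bibenzyl bis-silyl ether: aryl TBS ether of 15 (not isolated) | COc1ccc(CCc2cccc(Oc3ccc(CC(O[Si](C)(C)C(C)(C)C)C#C[Si](C(C)C)(C(C)C)C(C)C)cc3OCc3ccccc3)c2)cc1O[Si](C)(C)C(C)(C)C | intermediate
15 | rac-5-[2-(3-{2-(benzyloxy)-4-[2-(tert-butyldimethylsilyloxy)-4-(triisopropylsilyl)but-3-yn-1-yl]phenoxy}phenyl)ethyl]-2-methoxyphenol | COc1ccc(CCc2cccc(Oc3ccc(CC(O[Si](C)(C)C(C)(C)C)C#C[Si](C(C)C)(C(C)C)C(C)C)cc3OCc3ccccc3)c2)cc1O | intermediate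
16 | acryloyl chloride | C=CC(=O)Cl | starting material
17 | rac-aryl acrylate of 15 | COc1ccc(CCc2cccc(Oc3ccc(CC(O[Si](C)(C)C(C)(C)C)C#C[Si](C(C)C)(C(C)C)C(C)C)cc3OCc3ccccc3)c2)cc1OC(=O)C=C | intermediate
18 | rac-2-aryloxybuta-1,3-diene with silyl-protected alkynol arm | COc1ccc(CCc2cccc(Oc3ccc(CC(O[Si](C)(C)C(C)(C)C)C#C[Si](C(C)C)(C(C)C)C(C)C)cc3OCc3ccccc3)c2)cc1OC(=C)C=C | intermediate
19 | rac-1-(3-(benzyloxy)-4-{3-[2-(3-(buta-1,3-dien-2-yloxy)-4-methoxyphenyl)ethyl]phenoxy}phenyl)but-3-yn-2-ol | COc1ccc(CCc2cccc(Oc3ccc(CC(O)C#C)cc3OCc3ccccc3)c2)cc1OC(=C)C=C | intermediate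
20 | 1-(3-(benzyloxy)-4-{3-[2-(3-(buta-1,3-dien-2-yloxy)-4-methoxyphenyl)ethyl]phenoxy}phenyl)but-3-yn-2-one (open-chain aryloxydiene ynone) | COc1ccc(CCc2cccc(Oc3ccc(CC(=O)C#C)cc3OCc3ccccc3)c2)cc1OC(=C)C=C | intermediate
21 | macrocyclic cyclohexa-1,4-diene cycloadduct (1-aryloxy-4-acyl, not isolated) | COc1ccc2cc1OC1=CCC(=CC1)C(=O)Cc1ccc(c(OCc3ccccc3)c1)Oc1cccc(c1)CC2 | intermediate
22 | O-benzyl macrocyclic ketone (20-membered deoxybenzoin, carbonyl on ring B) | COc1ccc2cc1Oc1ccc(cc1)C(=O)Cc1ccc(c(OCc3ccccc3)c1)Oc1cccc(c1)CC2 | intermediate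
23 | pakyonol | COc1ccc2cc1Oc1ccc(cc1)CCc1ccc(c(O)c1)Oc1cccc(c1)CC2 | target

**Count and risks**
Total steps: 15. Longest linear sequence: 13 steps (steps 3–15, from 4-fluoro-3-hydroxybenzaldehyde); the ring A branch (steps 1–2) joins at step 9.

Step 14 (labelled as a new method). The macrocyclising cycloaddition may be too slow at the dilution needed, so that enolisation, thermal decomposition or oligomerisation of the ynone overtakes ring closure. The fallback builds ring B as a preformed arene and closes the macrocycle by carbonyl coupling, all known chemistry; it sets out from aldehyde 7 and borane 13 and returns to the route at 23. Aldehyde 7 would be coupled with alkylborane 13 (prepared from 3 with a deficiency of 9-BBN so that no B–H remains to reduce the formyl group) under the step 9 conditions to give the silyl ether aldehyde F1 in the flask, which carbonate in methanol would convert into the phenol aldehyde F2. SNAr of F2 with 4-fluorobenzaldehyde (K2CO3, DMF, 120 °C) would give the dialdehyde F3. Intramolecular McMurry coupling (TiCl4, Zn, pyridine, THF, reflux, slow addition) would close the 20-membered ring to the macrocyclic stilbene F4. Hydrogenation over Pd/C would saturate the stilbene and cleave the benzyl ether to reach 23.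

Step 11. The titanium methylidene may be captured by the alkyne in a [2+2] reaction, the aryl acrylate may polymerise under the Lewis-acidic conditions, or the aryloxydiene may hydrolyse during work-up. The fallback avoids carbonyl methylenation altogether; it sets out from phenol 15 and returns at 18. Palladium-catalysed allylic etherification of 15 with butadiene monoepoxide (Pd2(dba)3, racemic DACH-phenyl Trost ligand, CH2Cl2, rt) should give the branched allylic ether alcohol F5; its extra stereocentre is uncontrolled and is erased later. Appel iodination (I2, PPh3, imidazole) would give the iodide F6, and E2 elimination of HI across the allylic, oxygen-bearing C–H (KOtBu, THF, 0 °C) would deliver diene 18.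

Step 7. The acetylide may act as a base, so that enolisation and aldol self-condensation of the arylacetaldehyde compete with 1,2-addition. The fallback reverses the polarity of the C–C bond formation; it sets out from aldehyde 7 and returns at 11. Reduction of 7 with NaBH4 would give the benzylic alcohol F7, and SOCl2 would convert it into the benzylic chloride F8. Zinc insertion (Zn dust, LiCl, THF, rt; the aryl bromide is not touched) would give the benzylzinc chloride F9, which should add to 3-(triisopropylsilyl)propynal to furnish 11 without passing through an enolisable aldehyde.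

Further compounds
F1 | step 14 | 3-(benzyloxy)-4-{3-[2-(3-(tert-butyldimethylsilyloxy)-4-methoxyphenyl)ethyl]phenoxy}benzaldehyde | COc1ccc(CCc2cccc(Oc3ccc(C=O)cc3OCc3ccccc3)c2)cc1O[Si](C)(C)C(C)(C)C
F2 | step 14 | 3-(benzyloxy)-4-{3-[2-(3-hydroxy-4-methoxyphenyl)ethyl]phenoxy}benzaldehyde | COc1ccc(CCc2cccc(Oc3ccc(C=O)cc3OCc3ccccc3)c2)cc1O
F3 | step 14 | 3-(benzyloxy)-4-{3-[2-(3-(4-formylphenoxy)-4-methoxyphenyl)ethyl]phenoxy}benzaldehyde | COc1ccc(CCc2cccc(Oc3ccc(C=O)cc3OCc3ccccc3)c2)cc1Oc1ccc(C=O)cc1
F4 | step 14 | O-benzyl macrocyclic stilbene (E/Z mixture) | COc1ccc2cc1Oc1ccc(cc1)C=Cc1ccc(c(OCc3ccccc3)c1)Oc1cccc(c1)CC2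
F5 | step 11 | 2-aryloxybut-3-en-1-ol from phenol 15 (diastereomer mixture) | COc1ccc(CCc2cccc(Oc3ccc(CC(O[Si](C)(C)C(C)(C)C)C#C[Si](C(C)C)(C(C)C)C(C)C)cc3OCc3ccccc3)c2)cc1OC(CO)C=C
F6 | step 11 | 1-iodo-2-aryloxybut-3-ene from F5 (diastereomer mixture) | COc1ccc(CCc2cccc(Oc3ccc(CC(O[Si](C)(C)C(C)(C)C)C#C[Si](C(C)C)(C(C)C)C(C)C)cc3OCc3ccccc3)c2)cc1OC(CI)C=C
F7 | step 7 | [3-(benzyloxy)-4-(3-bromophenoxy)phenyl]methanol | OCc1ccc(Oc2cccc(Br)c2)c(OCc2ccccc2)c1
F8 | step 7 | 2-(benzyloxy)-1-(3-bromophenoxy)-4-(chloromethyl)benzene | ClCc1ccc(Oc2cccc(Br)c2)c(OCc2ccccc2)c1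
F9 | step 7 | [3-(benzyloxy)-4-(3-bromophenoxy)benzyl]zinc chloride | Cl[Zn]Cc1ccc(Oc2cccc(Br)c2)c(OCc2ccccc2)c1
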